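## Retrosynthetic overview

1. The target is opened at the C3 ester: global MOM removal follows esterification of a MOM-protected (2R,3R)-flavan-3-ol with MOM-ferulic acid, itself made by Heck coupling of an aryl bromide with acrylic acid.
2. Both stereocentres come from one racemic flavan-3-one, reduced to the cis-(2R,3R) alcohol by a Ru-catalysed hydrogenative dynamic kinetic resolution (the new step).
3. The ketone comes from a flav-3-ene (hydroboration/oxidation, then Dess–Martin); the flavene is made by Ni-catalysed C2–aryl coupling of a 2-ethoxy-2H-chromene (rings A and C) with the ring B boronic acid.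
4. Ring order: ring A (from resorcinol, third oxygen by Ir C–H borylation/oxidation), then ring C (Au-catalysed hydroarylation of the propargyl ether), then ring B (from resorcinol by ortho-lithiation and Ir C–H borylation) is attached, and the ferulate ring comes last.

Assumption: the (S)-xylbinap/(S)-daipen catalyst of step 12 is taken, by analogy with the hydrogenation of racemic 2-methoxycyclohexanone to its (1R,2S) alcohol, to give the (2R,3R) alcohol, and the (R)/(R) catalyst is used in the same way if the first run shows the opposite sense; racemic compounds are drawn as one enantiomer to show relative configuration, and reagents carry no compound number.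

## Route

Step 1
Reactants: 1 resorcinol
Product: 2 1,3-bis(methoxymethoxy)benzene
Conditions: NaH (2.4 equiv), MOMCl (2.4 equiv), DMF, 0 °C to rt
Reagents that add atoms: chloromethyl methyl ether (MOMCl), COCCl
Why: Williamson-type O-alkylation of both phenoxides gives the bis-MOM ether, which later directs lithiation and withstands every basic and metal-catalysed step.

Step 2
Reactants: 2 1,3-bis(methoxymethoxy)benzene
Product: 4 3,5-bis(methoxymethoxy)phenol, via pinacol boronate 3 (not isolated)
Conditions: [Ir(OMe)(cod)]2 (1 mol%), dtbpy (2 mol%), B2pin2 (0.6 equiv), THF, 80 °C; then 2 M NaOH, 30% H2O2, 0 °C to rt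
Reagents that add atoms: bis(pinacolato)diboron, CC1(C)OB(OC1(C)C)B1OC(C)(C)C(C)(C)O1; hydrogen peroxide, OO
Why: Sterically controlled iridium-catalysed C–H borylation takes the only C–H without an ortho substituent (C5), and oxidation of the C–B bond at the same carbon gives the phloroglucinol-type phenol.

Step 3
Reactants: 4 3,5-bis(methoxymethoxy)phenol; 5 propargyl bromide
Product: 6 1,3-bis(methoxymethoxy)-5-(prop-2-yn-1-yloxy)benzene
Conditions: K2CO3, acetone, reflux
Reagents that add atoms: none
Why: Williamson etherification of the phenoxide with the primary propargylic bromide.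

Step 4
Reactants: 6 1,3-bis(methoxymethoxy)-5-(prop-2-yn-1-yloxy)benzene
Product: 7 5,7-bis(methoxymethoxy)-2H-chromene
Conditions: Ph3PAuNTf2 (2 mol%), CH2Cl2, rt
Reagents that add atoms: none
Why: Gold-catalysed 6-endo-dig intramolecular hydroarylation (aryl C–H functionalisation) of the aryl propargyl ether closes ring C, and the two ortho positions are equivalent so only one chromene can form.

Step 5
Reactants: 7 5,7-bis(methoxymethoxy)-2H-chromene
Product: 8 racemic 2-ethoxy-5,7-bis(methoxymethoxy)-2H-chromene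
Conditions: DDQ (1.05 equiv), EtOH (10 equiv), 4 Å molecular sieves, CH2Cl2, −20 to 0 °C; NaHCO3 work-up, used crude
Reagents that add atoms: ethanol, CCO
Why: Oxidative C–H acetalisation, in which DDQ abstracts hydride from the allylic O–CH2 to give the aromatic 1-benzopyrylium ion that ethanol traps at C2; the acetal centre is racemic and is erased in step 9.

Step 6
Reactants: 2 1,3-bis(methoxymethoxy)benzene
Product: 11 2,6-bis(methoxymethoxy)phenol, via aryllithium 9 (not isolated), via lithium aryltrimethoxyborate 10 (not isolated)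
Conditions: n-BuLi (1.1 equiv), THF, 0 °C; B(OMe)3 (1.5 equiv), −78 °C to rt; AcOH, 30% H2O2, 0 °C to rt
Reagents that add atoms: n-butyllithium, [Li]CCCC; trimethyl borate, COB(OC)OC; hydrogen peroxide, OO
Why: Directed ortho-metalation at C2 between the two MOM ethers, followed by borylation and oxidation, puts the third oxygen of ring B between the other two.

Step 7
Reactants: 11 2,6-bis(methoxymethoxy)phenol
Product: 12 2-methoxy-1,3-bis(methoxymethoxy)benzene
Conditions: MeI (1.5 equiv), K2CO3, DMF, rt
Reagents that add atoms: iodomethane, CI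
Why: Williamson methylation of the only free phenol installs the 4'-methoxy group, which stays to the end.

Step 8
Reactants: 12 2-methoxy-1,3-bis(methoxymethoxy)benzene
Product: 14 [4-methoxy-3,5-bis(methoxymethoxy)phenyl]boronic acid, via pinacol boronate 13 (not isolated)
Conditions: [Ir(OMe)(cod)]2 (1.5 mol%), dtbpy (3 mol%), B2pin2 (0.6 equiv), THF, 80 °C; then NaIO4 (3 equiv), NH4OAc (3 equiv), acetone/H2O, rt
Reagents that add atoms: bis(pinacolato)diboron, CC1(C)OB(OC1(C)C)B1OC(C)(C)C(C)(C)O1; water, O
Why: Iridium-catalysed C–H borylation takes the only unhindered C–H (C5, para to the methoxy group), and periodate cleavage of the pinacol frees the boronic acid needed for the nickel coupling.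

Step 9
Reactants: 8 racemic 2-ethoxy-5,7-bis(methoxymethoxy)-2H-chromene; 14 [4-methoxy-3,5-bis(methoxymethoxy)phenyl]boronic acid
Product: 15 racemic 2-[4-methoxy-3,5-bis(methoxymethoxy)phenyl]-5,7-bis(methoxymethoxy)-2H-chromene
Conditions: Ni(cod)2 (10 mol%), PPh3 (20 mol%), 14 (1.5 equiv), dioxane/t-AmOH, 40 °C, argon, no base
Reagents that add atoms: none
Why: Nickel-catalysed C(sp3)–O activation and Suzuki–Miyaura-type coupling, in which the boronic acid assists ionisation of the acetal, zerovalent nickel gives an η3-benzopyranyl nickel species, and aryl transfer with reductive elimination at C2 forms the C2–C1' bond joining rings A/C to ring B as a racemate.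

Step 10
Reactants: 15 racemic 2-[4-methoxy-3,5-bis(methoxymethoxy)phenyl]-5,7-bis(methoxymethoxy)-2H-chromene
Product: 17 racemic (2R*,3S*)-2-[4-methoxy-3,5-bis(methoxymethoxy)phenyl]-5,7-bis(methoxymethoxy)chroman-3-ol, via alkylborane 16 (not isolated)
Conditions: BH3·THF (2 equiv), THF, 0 °C to rt; then 3 M NaOH, 30% H2O2, 0 °C
Reagents that add atoms: borane–tetrahydrofuran, B.C1CCOC1; hydrogen peroxide, OO
Why: Hydroboration–oxidation, in which boron adds to C3 (away from C4 and its peri MOM ether) on the face opposite the C2 aryl group and oxidation with retention gives the racemic 2,3-trans alcohol.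

Step 11
Reactants: 17 racemic (2R*,3S*)-2-[4-methoxy-3,5-bis(methoxymethoxy)phenyl]-5,7-bis(methoxymethoxy)chroman-3-ol
Product: 18 racemic 2-[4-methoxy-3,5-bis(methoxymethoxy)phenyl]-5,7-bis(methoxymethoxy)chroman-3-one
Conditions: Dess–Martin periodinane (1.5 equiv), water-saturated CH2Cl2, 0 °C to rt; used at once
Reagents that add atoms: none
Why: Dess–Martin oxidation under near-neutral conditions gives the flavan-3-one without touching the MOM ethers, and the C2 centre is deliberately left racemic for step 12.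

Step 12
Reactants: 18 racemic 2-[4-methoxy-3,5-bis(methoxymethoxy)phenyl]-5,7-bis(methoxymethoxy)chroman-3-one
Product: 19 (2R,3R)-2-[4-methoxy-3,5-bis(methoxymethoxy)phenyl]-5,7-bis(methoxymethoxy)chroman-3-ol
Conditions: RuCl2[(S)-xylbinap][(S)-daipen] (1 mol%), t-BuOK (10 mol%), H2 (8 atm), i-PrOH/THF 3:1, 25 °C, oxygen-free
Reagents that add atoms: none
Why: Proposed new method: base-promoted dynamic kinetic resolution of a racemic flavan-3-one by asymmetric hydrogenation, a ketone class on which this has not been shown; t-BuOK interconverts the two enantiomers of 18 through the C2 enolate (C2–H is flanked by the carbonyl, the ring oxygen and the aryl group), the chiral RuH2(diphosphine)(diamine) species transfers hydride and the N–H proton through an outer-sphere six-membered transition state to one enantiomer only, and hydride enters C3 from the face opposite the pseudo-equatorial C2 aryl group, so C2 (R) and C3 (R) are set together with aryl and hydroxyl cis; the closest known reaction type is the Noyori BINAP/diamine–Ru hydrogenative DKR of racemic 2-alkoxy- and 2-arylcyclohexanones to cis alcohols, and the cis preference matches the known LiBH(s-Bu)3 reduction of flavan-3-ones.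

Step 13
Reactants: 20 anisole
Product: 23 2-methoxyphenol, via 2-lithioanisole 21 (not isolated), via lithium aryltrimethoxyborate 22 (not isolated)
Conditions: n-BuLi (1.1 equiv), TMEDA (1.1 equiv), Et2O, 0 °C to rt; B(OMe)3, −78 °C to rt; AcOH, 30% H2O2, 0 °C to rt
Reagents that add atoms: n-butyllithium, [Li]CCCC; trimethyl borate, COB(OC)OC; hydrogen peroxide, OO
Why: Directed ortho-metalation of anisole, borylation and oxidation place the hydroxyl next to the methoxy group with full regiocontrol.

Step 14
Reactants: 23 2-methoxyphenol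
Product: 24 4-bromo-2-methoxyphenol
Conditions: NBS (1.0 equiv), MeCN, −10 °C to rt
Reagents that add atoms: N-bromosuccinimide, BrN1C(=O)CCC1=O
Why: Electrophilic aromatic bromination goes para to the hydroxyl group, the stronger director.

Step 15
Reactants: 24 4-bromo-2-methoxyphenol
Product: 25 4-bromo-2-methoxy-1-(methoxymethoxy)benzene
Conditions: NaH (1.2 equiv), MOMCl (1.2 equiv), THF/DMF, 0 °C to rt
Reagents that add atoms: chloromethyl methyl ether (MOMCl), COCCl
Why: Williamson-type MOM protection masks the phenol for the Heck and esterification steps, and it falls together with the other MOM groups at the end.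

Step 16
Reactants: 25 4-bromo-2-methoxy-1-(methoxymethoxy)benzene; 26 acrylic acid
Product: 27 (E)-3-[3-methoxy-4-(methoxymethoxy)phenyl]prop-2-enoic acid
Conditions: Pd(OAc)2 (2 mol%), P(o-tol)3 (6 mol%), Et3N (3 equiv), DMF, 100 °C; cold aq citric acid to pH 4
Reagents that add atoms: none
Why: Mizoroki–Heck coupling, in which oxidative addition of zerovalent palladium to the aryl bromide, syn-carbopalladation of the acrylate and syn β-hydride elimination give only the (E)-cinnamic acid.

Step 17
Reactants: 19 (2R,3R)-2-[4-methoxy-3,5-bis(methoxymethoxy)phenyl]-5,7-bis(methoxymethoxy)chroman-3-ol; 27 (E)-3-[3-methoxy-4-(methoxymethoxy)phenyl]prop-2-enoic acid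
Product: 28 (2R,3R)-2-[4-methoxy-3,5-bis(methoxymethoxy)phenyl]-5,7-bis(methoxymethoxy)chroman-3-yl (E)-3-[3-methoxy-4-(methoxymethoxy)phenyl]prop-2-enoate
Conditions: DCC (1.5 equiv), DMAP (0.2 equiv), 27 (1.3 equiv), CH2Cl2, 0 °C to rt
Reagents that add atoms: none
Why: Steglich esterification acylates the hindered axial 3-OH through the acylpyridinium ion at oxygen, so neither C2 nor C3 is touched and the alkene stays (E).

Step 18
Reactants: 28 (2R,3R)-2-[4-methoxy-3,5-bis(methoxymethoxy)phenyl]-5,7-bis(methoxymethoxy)chroman-3-yl (E)-3-[3-methoxy-4-(methoxymethoxy)phenyl]prop-2-enoate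
Product: 29 4'-O-methylepigallocatechin-3-O-ferulate
Conditions: HCl (2 M in MeOH)/THF 1:1, 0 °C to rt, argon; NaHCO3 work-up
Reagents that add atoms: none
Why: Acid-catalysed transacetalisation to methanol removes all five MOM ethers as dimethoxymethane under conditions meant to be too mild for ester methanolysis, C2 epimerisation or cleavage of the two methyl ethers, and the alkene survives because no reductant is used.

## Compound list

1 | resorcinol | Oc1cccc(O)c1 | starting material
2 | 1,3-bis(methoxymethoxy)benzene | COCOc1cccc(OCOC)c1 | intermediate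
3 | 2-[3,5-bis(methoxymethoxy)phenyl]-4,4,5,5-tetramethyl-1,3,2-dioxaborolane | COCOc1cc(OCOC)cc(c1)B1OC(C)(C)C(C)(C)O1 | intermediate
4 | 3,5-bis(methoxymethoxy)phenol | COCOc1cc(O)cc(OCOC)c1 | intermediate
5 | propargyl bromide (3-bromoprop-1-yne) | BrCC#C | starting material
6 | 1,3-bis(methoxymethoxy)-5-(prop-2-yn-1-yloxy)benzene | C#CCOc1cc(OCOC)cc(OCOC)c1 | intermediate
7 | 5,7-bis(methoxymethoxy)-2H-chromene | COCOc1cc(OCOC)c2C=CCOc2c1 | intermediate
8 | racemic 2-ethoxy-5,7-bis(methoxymethoxy)-2H-chromene | CCOC1C=Cc2c(OCOC)cc(OCOC)cc2O1 | intermediate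
9 | [2,6-bis(methoxymethoxy)phenyl]lithium | [Li]c1c(OCOC)cccc1OCOC | intermediate
10 | lithium [2,6-bis(methoxymethoxy)phenyl]trimethoxyborate | [Li+].COCOc1cccc(OCOC)c1[B-](OC)(OC)OC | intermediate
11 | 2,6-bis(methoxymethoxy)phenol | COCOc1cccc(OCOC)c1O | intermediate
12 | 2-methoxy-1,3-bis(methoxymethoxy)benzene | COCOc1cccc(OCOC)c1OC | intermediate
13 | 2-[4-methoxy-3,5-bis(methoxymethoxy)phenyl]-4,4,5,5-tetramethyl-1,3,2-dioxaborolane | COCOc1cc(cc(OCOC)c1OC)B1OC(C)(C)C(C)(C)O1 | intermediate
14 | [4-methoxy-3,5-bis(methoxymethoxy)phenyl]boronic acid | COCOc1cc(cc(OCOC)c1OC)B(O)O | intermediate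
15 | racemic 2-[4-methoxy-3,5-bis(methoxymethoxy)phenyl]-5,7-bis(methoxymethoxy)-2H-chromene | COCOc1cc(OCOC)c2C=CC(Oc2c1)c1cc(OCOC)c(OC)c(OCOC)c1 | intermediate
16 | racemic 2,3-trans-{2-[4-methoxy-3,5-bis(methoxymethoxy)phenyl]-5,7-bis(methoxymethoxy)chroman-3-yl}borane (one enantiomer drawn) | B[C@H]1Cc2c(OCOC)cc(OCOC)cc2O[C@@H]1c1cc(OCOC)c(OC)c(OCOC)c1 | intermediate
17 | racemic (2R*,3S*)-2-[4-methoxy-3,5-bis(methoxymethoxy)phenyl]-5,7-bis(methoxymethoxy)chroman-3-ol (2,3-trans, one enantiomer drawn) | O[C@H]1Cc2c(OCOC)cc(OCOC)cc2O[C@@H]1c1cc(OCOC)c(OC)c(OCOC)c1 | intermediate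
18 | racemic 2-[4-methoxy-3,5-bis(methoxymethoxy)phenyl]-5,7-bis(methoxymethoxy)chroman-3-one | COCOc1cc(OCOC)c2CC(=O)C(Oc2c1)c1cc(OCOC)c(OC)c(OCOC)c1 | intermediate
19 | (2R,3R)-2-[4-methoxy-3,5-bis(methoxymethoxy)phenyl]-5,7-bis(methoxymethoxy)chroman-3-ol | O[C@@H]1Cc2c(OCOC)cc(OCOC)cc2O[C@@H]1c1cc(OCOC)c(OC)c(OCOC)c1 | intermediate
20 | anisole | COc1ccccc1 | starting material
21 | (2-methoxyphenyl)lithium | [Li]c1ccccc1OC | intermediate
22 | lithium trimethoxy(2-methoxyphenyl)borate | [Li+].COc1ccccc1[B-](OC)(OC)OC | intermediate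
23 | 2-methoxyphenol | COc1ccccc1O | intermediate
24 | 4-bromo-2-methoxyphenol | COc1cc(Br)ccc1O | intermediate
25 | 4-bromo-2-methoxy-1-(methoxymethoxy)benzene | COCOc1ccc(Br)cc1OC | intermediate
26 | acrylic acid | C=CC(=O)O | starting material
27 | (E)-3-[3-methoxy-4-(methoxymethoxy)phenyl]prop-2-enoic acid | COCOc1ccc(/C=C/C(=O)O)cc1OC | intermediate
28 | (2R,3R)-2-[4-methoxy-3,5-bis(methoxymethoxy)phenyl]-5,7-bis(methoxymethoxy)chroman-3-yl (E)-3-[3-methoxy-4-(methoxymethoxy)phenyl]prop-2-enoate | COCOc1ccc(/C=C/C(=O)O[C@@H]2Cc3c(OCOC)cc(OCOC)cc3O[C@@H]2c2cc(OCOC)c(OC)c(OCOC)c2)cc1OC | intermediate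
29 | 4'-O-methylepigallocatechin-3-O-ferulate, (2R,3R)-2-(3,5-dihydroxy-4-methoxyphenyl)-5,7-dihydroxychroman-3-yl (E)-3-(4-hydroxy-3-methoxyphenyl)prop-2-enoate | COc1cc(/C=C/C(=O)O[C@@H]2Cc3c(O)cc(O)cc3O[C@@H]2c2cc(O)c(OC)c(O)c2)ccc1O | target

## Step count

Total steps: 18.
Longest linear sequence: 11 steps (1, 2, 3, 4, 5, 9, 10, 11, 12, 17, 18).

## Steps most likely to fail, with fallbacks

**Step 12 (the proposed hydrogenative DKR).** The risk is that C2 epimerisation is slow relative to reduction, or that the catalyst separates the two ketone enantiomers poorly, giving low ee or trans alcohol. The fallback uses known chemistry and sets out from ketone 18. Reduction with LiBH(s-Bu)3 in THF at −78 °C, which is known to attack flavan-3-ones anti to the C2 aryl group, gives the racemic 2,3-cis alcohol F2. Acylation with (1S)-camphanic chloride (Et3N, DMAP, CH2Cl2) gives the (2R,3R) camphanate F3 and the (2S,3S) camphanate F4, which are separated by chromatography or crystallisation. Methanolysis of F3 (K2CO3, MeOH/THF, rt) comes back to the route at alcohol 19.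

**Step 9 (nickel coupling of the electron-rich chromene acetal).** The risk is that acetal 8 decomposes or that the nickel cycle stalls with this donor-rich pair. The fallback sets out from boronic acid 14 together with phenol 4 and builds ring C by condensation instead of cross-coupling at C2. An oxidative Heck reaction of 14 with acrolein (Pd(OAc)2, 2,9-dimethyl-1,10-phenanthroline, p-benzoquinone, MeCN, rt) gives (E)-3-[4-methoxy-3,5-bis(methoxymethoxy)phenyl]prop-2-enal F1. Condensation of F1 with 4 (PhB(OH)2, catalytic propionic acid, toluene, reflux with water removal) runs through the ortho-quinone methide and an oxa-6π electrocyclisation and comes back to the route at flavene 15. Steps 3 to 5 are then not needed.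

**Step 18 (acidic removal of five MOM groups from the ester).** The risk is methanolysis of the ferulate, alkylation of ring A by formaldehyde equivalents, or C2 epimerisation. The fallback changes the phenol protection to silyl ethers and sets out from alcohol 19 and bromophenol 24.
- Acid removal of the four MOM groups from 19 (HCl, MeOH, rt), where no ester is present, gives (2R,3R)-2-(3,5-dihydroxy-4-methoxyphenyl)chromane-3,5,7-triol F5.
- TBSCl and imidazole in DMF silylate the four phenols and leave the hindered 3-OH free, giving the tetra-TBS ether F6.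
- In parallel, 24 is silylated (TBSCl, imidazole) to (4-bromo-2-methoxyphenoxy)(tert-butyl)dimethylsilane F7, and Heck coupling with 26 (Pd(OAc)2, P(o-tol)3, Et3N, DMF) gives (E)-3-[4-(tert-butyldimethylsilyloxy)-3-methoxyphenyl]prop-2-enoic acid F8.
- DCC/DMAP esterification of F6 with F8 gives the penta-TBS ester F9.
- HF·pyridine in THF/pyridine at 0 °C removes the silyl groups and comes back to the route at target 29.

## Further compounds

F1 | step 9 | (E)-3-[4-methoxy-3,5-bis(methoxymethoxy)phenyl]prop-2-enal | COCOc1cc(/C=C/C=O)cc(OCOC)c1OC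
F2 | step 12 | racemic (2R*,3R*)-2-[4-methoxy-3,5-bis(methoxymethoxy)phenyl]-5,7-bis(methoxymethoxy)chroman-3-ol (2,3-cis, the 2S,3S enantiomer drawn, 1:1 with 19) | O[C@H]1Cc2c(OCOC)cc(OCOC)cc2O[C@H]1c1cc(OCOC)c(OC)c(OCOC)c1
F3 | step 12 | (2R,3R)-2-[4-methoxy-3,5-bis(methoxymethoxy)phenyl]-5,7-bis(methoxymethoxy)chroman-3-yl (1S,4R)-4,7,7-trimethyl-3-oxo-2-oxabicyclo[2.2.1]heptane-1-carboxylate | O=C(O[C@@H]1Cc2c(OCOC)cc(OCOC)cc2O[C@@H]1c1cc(OCOC)c(OC)c(OCOC)c1)[C@@]12CC[C@@](C)(C(=O)O1)C2(C)C
F4 | step 12 | (2S,3S)-2-[4-methoxy-3,5-bis(methoxymethoxy)phenyl]-5,7-bis(methoxymethoxy)chroman-3-yl (1S,4R)-4,7,7-trimethyl-3-oxo-2-oxabicyclo[2.2.1]heptane-1-carboxylate | O=C(O[C@H]1Cc2c(OCOC)cc(OCOC)cc2O[C@H]1c1cc(OCOC)c(OC)c(OCOC)c1)[C@@]12CC[C@@](C)(C(=O)O1)C2(C)C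
F5 | step 18 | (2R,3R)-2-(3,5-dihydroxy-4-methoxyphenyl)chromane-3,5,7-triol | O[C@@H]1Cc2c(O)cc(O)cc2O[C@@H]1c1cc(O)c(OC)c(O)c1
F6 | step 18 | (2R,3R)-2-[3,5-bis(tert-butyldimethylsilyloxy)-4-methoxyphenyl]-5,7-bis(tert-butyldimethylsilyloxy)chroman-3-ol | O[C@@H]1Cc2c(O[Si](C)(C)C(C)(C)C)cc(O[Si](C)(C)C(C)(C)C)cc2O[C@@H]1c1cc(O[Si](C)(C)C(C)(C)C)c(OC)c(O[Si](C)(C)C(C)(C)C)c1
F7 | step 18 | (4-bromo-2-methoxyphenoxy)(tert-butyl)dimethylsilane | COc1cc(Br)ccc1O[Si](C)(C)C(C)(C)C
F8 | step 18 | (E)-3-[4-(tert-butyldimethylsilyloxy)-3-methoxyphenyl]prop-2-enoic acid | COc1cc(/C=C/C(=O)O)ccc1O[Si](C)(C)C(C)(C)C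
F9 | step 18 | (2R,3R)-2-[3,5-bis(tert-butyldimethylsilyloxy)-4-methoxyphenyl]-5,7-bis(tert-butyldimethylsilyloxy)chroman-3-yl (E)-3-[4-(tert-butyldimethylsilyloxy)-3-methoxyphenyl]prop-2-enoate | COc1cc(/C=C/C(=O)O[C@@H]2Cc3c(O[Si](C)(C)C(C)(C)C)cc(O[Si](C)(C)C(C)(C)C)cc3O[C@@H]2c2cc(O[Si](C)(C)C(C)(C)C)c(OC)c(O[Si](C)(C)C(C)(C)C)c2)ccc1O[Si](C)(C)C(C)(C)C
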